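**Plan**

- Retrosynthesis: after removal of the O-benzyl and O-silyl groups, the stilbene is cut at the bond between C5 of the benzofuran and the vinyl carbon (Mizoroki–Heck). The dihydrofuran of the resulting 5-bromo-2,3-dihydrobenzofuran is then cut at O1–C2 and C2–C3.
- Enabling feature: in the dihydrofuran ring C2 is bonded to both O1 and C3, and C3 sits on C3a next to the oxygen-bearing C7a. C2 with its syringyl group can therefore come as a one-carbon sulfonium ylide, and O1–C7a–C3a–C3 as an ortho-quinone methide whose exocyclic carbon is C3.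
- Forward: ortho-hydroxyalkylation of 4-bromo-2-methoxyphenol and hydroxyl-to-sulfinate exchange give the methide precursor. Syringaldehyde and (2S,5S)-hexane-2,5-diol give the chiral benzylthiolanium salt. Their (4+1) annulation closes the only new ring; desilylation, Heck coupling and debenzylation finish the route.
- Stereochemistry: C2 comes from reagent control by the twofold-symmetric (2R,5R)-2,5-dimethylthiolane, made from the diol by double inversion. C3 comes from the trans-selective addition in the same step, and the E alkene from the Heck reaction.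

Key step: step 9

Assumption: the sense of induction of the (2R,5R)-thiolanium ylide is taken from the face preference such benzylic ylides show toward aldehydes, which here corresponds to 2R after inversion; if the annulation shows the opposite sense, the enantiomeric sulfide from (2R,5R)-hexane-2,5-diol is used and nothing else changes.

**Route**

Step 1
Reactants: 1 4-bromo-2-methoxyphenol; 2 (tert-butyldimethylsilyloxy)acetaldehyde
Product: 4 racemic 4-bromo-2-[2-(tert-butyldimethylsilyloxy)-1-hydroxyethyl]-6-methoxyphenol, via bromomagnesium phenoxide 3 (not isolated)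
Conditions: EtMgBr (1.0 equiv), Et2O, 0 °C; solvent changed to CH2Cl2; 2, rt; aq. NH4Cl
Reagents that add atoms: none
Why: Ortho-selective hydroxyalkylation of a magnesium phenoxide, a magnesium-templated Friedel–Crafts-type aldol known for α-alkoxy aldehydes: the aldehyde, held on magnesium by its carbonyl and silyloxy oxygens, is delivered through a cyclic transition state to the one free carbon ortho to the phenoxide oxygen (the para carbon carries bromine), and the racemic carbinol centre is erased in step 9.

Step 2
Reactants: 4 racemic 4-bromo-2-[2-(tert-butyldimethylsilyloxy)-1-hydroxyethyl]-6-methoxyphenol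
Product: 5 racemic 4-bromo-2-methoxy-6-[2-(tert-butyldimethylsilyloxy)-1-(4-methylbenzenesulfonyl)ethyl]phenol
Conditions: p-TolSO2H (1.5 equiv), 4 Å MS, CH2Cl2, rt
Reagents that add atoms: p-toluenesulfinic acid, Cc1ccc(cc1)S(=O)O
Why: Acid-promoted SN1-type exchange of an ortho-hydroxybenzylic hydroxyl for sulfinate bound through sulfur is the standard entry to 2-(1-sulfonylalkyl)phenols, and the mild sulfinic acid in dry CH2Cl2 should leave the primary silyl ether in place.

Step 3
Reactants: 6 syringaldehyde (4-hydroxy-3,5-dimethoxybenzaldehyde)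
Product: 7 4-benzyloxy-3,5-dimethoxybenzaldehyde
Conditions: BnBr, K2CO3, DMF, 60 °C
Reagents that add atoms: benzyl bromide, BrCc1ccccc1
Why: Williamson etherification of the acidic, para-formyl-activated phenol, which gives a base-stable ether that cannot unmask a para-oxido group next to the later sulfonium centre.

Step 4
Reactants: 7 4-benzyloxy-3,5-dimethoxybenzaldehyde
Product: 8 (4-benzyloxy-3,5-dimethoxyphenyl)methanol
Conditions: NaBH4, MeOH, 0 °C
Reagents that add atoms: none
Why: Borohydride reduction of an aromatic aldehyde to the benzylic alcohol, with no other reducible group present.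

Step 5
Reactants: 8 (4-benzyloxy-3,5-dimethoxyphenyl)methanol
Product: 9 4-benzyloxy-3,5-dimethoxybenzyl bromide
Conditions: PBr3, CH2Cl2, 0 °C, short reaction time; used without storage
Reagents that add atoms: phosphorus tribromide, BrP(Br)Br
Why: Bromination of an electron-rich benzylic alcohol through its phosphite ester, fast enough at 0 °C that the aryl benzyl ether should not be touched.

Step 6
Reactants: 10 (2S,5S)-hexane-2,5-diol
Product: 11 (2S,5S)-hexane-2,5-diyl dimethanesulfonate
Conditions: MsCl, Et3N, CH2Cl2, −20 → 0 °C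
Reagents that add atoms: methanesulfonyl chloride, CS(=O)(=O)Cl
Why: O-Sulfonylation forms only O–S bonds, so both carbinol centres keep their configuration.

Step 7
Reactants: 11 (2S,5S)-hexane-2,5-diyl dimethanesulfonate
Product: 12 (2R,5R)-2,5-dimethylthiolane
Conditions: Na2S·9H2O, EtOH, rt → 50 °C
Reagents that add atoms: sodium sulfide, [Na+].[Na+].[S-2]
Why: Double SN2 displacement by sulfide, the second one an intramolecular 5-exo-tet closure, inverts both centres (S,S to R,R) and gives the twofold-symmetric trans sulfide.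

Step 8
Reactants: 9 4-benzyloxy-3,5-dimethoxybenzyl bromide; 12 (2R,5R)-2,5-dimethylthiolane
Product: 13 (2R,5R)-1-(4-benzyloxy-3,5-dimethoxybenzyl)-2,5-dimethylthiolan-1-ium tetrafluoroborate
Conditions: AgBF4, CH2Cl2, 0 °C → rt, dark
Reagents that add atoms: silver tetrafluoroborate, [Ag+].F[B-](F)(F)F
Why: S-Alkylation of the hindered sulfide is driven by silver-assisted removal of bromide, and because the two sulfur lone pairs are equivalent in the twofold-symmetric thiolane a single sulfonium salt results.

Step 9
Reactants: 5 racemic 4-bromo-2-methoxy-6-[2-(tert-butyldimethylsilyloxy)-1-(4-methylbenzenesulfonyl)ethyl]phenol; 13 (2R,5R)-1-(4-benzyloxy-3,5-dimethoxybenzyl)-2,5-dimethylthiolan-1-ium tetrafluoroborate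
Product: 17 (2R,3S)-2-(4-benzyloxy-3,5-dimethoxyphenyl)-5-bromo-3-[(tert-butyldimethylsilyloxy)methyl]-7-methoxy-2,3-dihydrobenzofuran, via ortho-quinone methide 14 (not isolated), via sulfonium ylide 15 (not isolated), via sulfonium phenoxide betaine 16 (not isolated)
Conditions: Cs2CO3 (3 equiv), MeCN/CH2Cl2, 0 °C → rt; 5 added slowly to 13 (1.3 equiv)
Reagents that add atoms: none
Why: Cs2CO3 turns phenol 5 into its phenoxide, which expels toluenesulfinate to give ortho-quinone methide 14, and deprotonates salt 13 to the benzylic ylide 15; the ylide carbon adds to the exocyclic methide carbon with return of aromaticity (C2–C3, betaine 16), and the phenoxide then displaces the thiolane at the sulfonium carbon with inversion (O1–C2). The closest known reaction is the (4+1) annulation of sulfonium ylides with ortho-quinone methides released from 2-(1-sulfonylalkyl)phenols, which delivers trans-2,3-dihydrobenzofurans. The dihydrofuran, the only ring formed, closes by a 5-exo-tet displacement. C2 is controlled by the twofold-symmetric thiolane: sulfur is not stereogenic so only one salt exists, a flanking methyl group shields one face of the ylide carbon, and inversion on closure then gives the 2R centre. C3 is set in the same addition, relative to C2, by an approach that keeps the syringyl ring and the silyloxymethyl arm apart and so leads to the trans ring; because the addition regains the arene and closure should outpace deprotonation of 16, a lapse in this relative control would surface as the separable cis isomer and not as the enantiomer. The step needs enantio- and trans-selectivity plus attack at the methide carbon only: the chiral sulfide and the steric demand of the two carbon substituents supply the first two, while the aromatization gained on 1,4-addition and the poorly leaving silyl ether (no β-elimination from the sulfone) secure the third.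

Step 10
Reactants: 17 (2R,3S)-2-(4-benzyloxy-3,5-dimethoxyphenyl)-5-bromo-3-[(tert-butyldimethylsilyloxy)methyl]-7-methoxy-2,3-dihydrobenzofuran
Product: 18 [(2R,3S)-2-(4-benzyloxy-3,5-dimethoxyphenyl)-5-bromo-7-methoxy-2,3-dihydrobenzofuran-3-yl]methanol
Conditions: TBAF, THF, 0 °C → rt; aq. NH4Cl
Reagents that add atoms: none
Why: Fluoride cleaves the Si–O bond of the primary silyl ether, and neither C2–H nor C3–H is acidic enough for the basic medium to touch the stereocentres.

Step 11
Reactants: 19 3,5-bis(benzyloxy)benzaldehyde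
Product: 20 3,5-bis(benzyloxy)styrene
Conditions: MePPh3Br, KOtBu, THF, 0 °C → rt
Reagents that add atoms: methyltriphenylphosphonium bromide, C[P+](c1ccccc1)(c1ccccc1)c1ccccc1.[Br-]
Why: Wittig methylenation of a non-enolizable aromatic aldehyde with the unstabilized ylide.

Step 12
Reactants: 18 [(2R,3S)-2-(4-benzyloxy-3,5-dimethoxyphenyl)-5-bromo-7-methoxy-2,3-dihydrobenzofuran-3-yl]methanol; 20 3,5-bis(benzyloxy)styrene
Product: 21 [(2R,3S)-2-(4-benzyloxy-3,5-dimethoxyphenyl)-5-[(E)-2-(3,5-dibenzyloxyphenyl)ethenyl]-7-methoxy-2,3-dihydrobenzofuran-3-yl]methanol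
Conditions: Pd2(dba)3 (2.5 mol %), [HP(t-Bu)3]BF4 (10 mol %), Cy2NMe, 1,4-dioxane, 80 °C
Reagents that add atoms: none
Why: Mizoroki–Heck reaction: the electron-rich aryl bromide adds oxidatively to the zerovalent palladium–P(t-Bu)3 catalyst, the styrene inserts at its terminal carbon, and syn β-hydride elimination gives the E-stilbene, with the free alcohol and benzyl ethers as spectators.

Step 13
Reactants: 21 [(2R,3S)-2-(4-benzyloxy-3,5-dimethoxyphenyl)-5-[(E)-2-(3,5-dibenzyloxyphenyl)ethenyl]-7-methoxy-2,3-dihydrobenzofuran-3-yl]methanol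
Product: 22 gnetucleistol F, 5-[(E)-2-[(2R,3S)-2-(4-hydroxy-3,5-dimethoxyphenyl)-3-(hydroxymethyl)-7-methoxy-2,3-dihydrobenzofuran-5-yl]ethenyl]benzene-1,3-diol
Conditions: BCl3 (6 equiv), C6HMe5 (10 equiv), CH2Cl2, −78 °C; MeOH quench at −78 °C
Reagents that add atoms: none
Why: Lewis-acid cleavage of aryl benzyl ethers, in which each benzyl cation released from the boron-complexed ether is trapped by pentamethylbenzene (Friedel–Crafts); at −78 °C this should spare the aryl methyl ethers, the alkene and both stereocentres.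

**Compound list**

1 | 4-bromo-2-methoxyphenol | COc1cc(Br)ccc1O | starting material
2 | (tert-butyldimethylsilyloxy)acetaldehyde | O=CCO[Si](C)(C)C(C)(C)C | starting material
3 | bromomagnesium 4-bromo-2-methoxyphenoxide | COc1cc(Br)ccc1O[Mg]Br | intermediate (not isolated)
4 | racemic 4-bromo-2-[2-(tert-butyldimethylsilyloxy)-1-hydroxyethyl]-6-methoxyphenol | COc1cc(Br)cc(C(O)CO[Si](C)(C)C(C)(C)C)c1O | intermediate
5 | racemic 4-bromo-2-methoxy-6-[2-(tert-butyldimethylsilyloxy)-1-(4-methylbenzenesulfonyl)ethyl]phenol | COc1cc(Br)cc(C(CO[Si](C)(C)C(C)(C)C)S(=O)(=O)c2ccc(C)cc2)c1O | intermediate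
6 | syringaldehyde | COc1cc(C=O)cc(OC)c1O | starting material
7 | 4-benzyloxy-3,5-dimethoxybenzaldehyde | COc1cc(C=O)cc(OC)c1OCc1ccccc1 | intermediate
8 | (4-benzyloxy-3,5-dimethoxyphenyl)methanol | COc1cc(CO)cc(OC)c1OCc1ccccc1 | intermediate
9 | 4-benzyloxy-3,5-dimethoxybenzyl bromide | COc1cc(CBr)cc(OC)c1OCc1ccccc1 | intermediate
10 | (2S,5S)-hexane-2,5-diol | C[C@H](O)CC[C@H](C)O | starting material
11 | (2S,5S)-hexane-2,5-diyl dimethanesulfonate | C[C@H](OS(C)(=O)=O)CC[C@H](C)OS(C)(=O)=O | intermediate
12 | (2R,5R)-2,5-dimethylthiolane | C[C@@H]1CC[C@@H](C)S1 | intermediate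
13 | (2R,5R)-1-(4-benzyloxy-3,5-dimethoxybenzyl)-2,5-dimethylthiolan-1-ium tetrafluoroborate | COc1cc(C[S+]2[C@H](C)CC[C@H]2C)cc(OC)c1OCc1ccccc1.F[B-](F)(F)F | intermediate
14 | 4-bromo-6-[2-(tert-butyldimethylsilyloxy)ethylidene]-2-methoxycyclohexa-2,4-dien-1-one (ortho-quinone methide) | COC1=CC(Br)=CC(=CCO[Si](C)(C)C(C)(C)C)C1=O | intermediate (not isolated)
15 | (2R,5R)-2,5-dimethylthiolanium (4-benzyloxy-3,5-dimethoxyphenyl)methylide | COc1cc([CH-][S+]2[C@H](C)CC[C@H]2C)cc(OC)c1OCc1ccccc1 | intermediate (not isolated)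
16 | (2R,5R)-1-[(1S,2S)-1-(4-benzyloxy-3,5-dimethoxyphenyl)-2-(5-bromo-3-methoxy-2-oxidophenyl)-3-(tert-butyldimethylsilyloxy)propyl]-2,5-dimethylthiolan-1-ium (betaine) | COc1cc([C@H]([C@H](CO[Si](C)(C)C(C)(C)C)c3cc(Br)cc(OC)c3[O-])[S+]2[C@H](C)CC[C@H]2C)cc(OC)c1OCc1ccccc1 | intermediate (not isolated)
17 | (2R,3S)-2-(4-benzyloxy-3,5-dimethoxyphenyl)-5-bromo-3-[(tert-butyldimethylsilyloxy)methyl]-7-methoxy-2,3-dihydrobenzofuran | COc1cc([C@@H]2Oc3c(OC)cc(Br)cc3[C@H]2CO[Si](C)(C)C(C)(C)C)cc(OC)c1OCc1ccccc1 | intermediate
18 | [(2R,3S)-2-(4-benzyloxy-3,5-dimethoxyphenyl)-5-bromo-7-methoxy-2,3-dihydrobenzofuran-3-yl]methanol | COc1cc([C@@H]2Oc3c(OC)cc(Br)cc3[C@H]2CO)cc(OC)c1OCc1ccccc1 | intermediate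
19 | 3,5-bis(benzyloxy)benzaldehyde | O=Cc1cc(OCc2ccccc2)cc(OCc2ccccc2)c1 | starting material
20 | 3,5-bis(benzyloxy)styrene | C=Cc1cc(OCc2ccccc2)cc(OCc2ccccc2)c1 | intermediate
21 | [(2R,3S)-2-(4-benzyloxy-3,5-dimethoxyphenyl)-5-[(E)-2-(3,5-dibenzyloxyphenyl)ethenyl]-7-methoxy-2,3-dihydrobenzofuran-3-yl]methanol | COc1cc([C@@H]2Oc3c(OC)cc(/C=C/c4cc(OCc5ccccc5)cc(OCc5ccccc5)c4)cc3[C@H]2CO)cc(OC)c1OCc1ccccc1 | intermediate
22 | gnetucleistol F | COc1cc([C@@H]2Oc3c(OC)cc(/C=C/c4cc(O)cc(O)c4)cc3[C@H]2CO)cc(OC)c1O | target

**Totals**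

Total step count: 13 steps.
Longest linear sequence: 8 steps (6 → 7 → 8 → 9 → 13 → 17 → 18 → 21 → 22; steps 3, 4, 5, 8, 9, 10, 12, 13).

**Steps most likely to fail**

Step 9. The hindered, semistabilized ylide may discriminate poorly between its two faces, or add so slowly that the quinone methide is lost to tautomerization and self-condensation, so that the annulation product forms in low enantiomeric purity or not cleanly. The fallback takes the stereochemistry from resolution and sets out from 9 and 5. Bromide 9 is stirred with tetrahydrothiophene in acetone to give 1-(4-benzyloxy-3,5-dimethoxybenzyl)thiolan-1-ium bromide F1. Its unhindered ylide should annulate with 5 (Cs2CO3, CH2Cl2, rt) to the racemic trans-2-(4-benzyloxy-3,5-dimethoxyphenyl)-5-bromo-3-[(tert-butyldimethylsilyloxy)methyl]-7-methoxy-2,3-dihydrobenzofuran F2. TBAF in THF then gives the racemic trans alcohol F3, and preparative HPLC on a cellulose tris(3,5-dimethylphenylcarbamate) phase separates the enantiomers; the (2R,3S) enantiomer is 18, where the route is rejoined.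

Step 1. The bromine-deactivated phenoxide, whose magnesium is also chelated by the neighbouring methoxy group, may attack the aldehyde sluggishly, or the benzylic magnesium alkoxide formed may ionize and alkylate a second phenoxide. The fallback replaces the templated electrophilic substitution by a halogen–metal exchange and sets out from 1. Iodination ortho to the hydroxyl (N-iodosuccinimide, catalytic TsOH, MeCN) gives 4-bromo-2-iodo-6-methoxyphenol F4. Deprotonation with MeMgCl and selective iodine–magnesium exchange with i-PrMgCl·LiCl (THF, −20 °C) leave the bromine in place, and the aryl Grignard reagent adds to aldehyde 2 to return to the route at 4.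

Step 13. During the threefold ether cleavage, benzyl cations may alkylate the resorcinol ring before the scavenger traps them, and the acid may protonate the electron-rich stilbene and start oligomerization. The fallback removes the benzyl group before either of these groups exists and sets out from 18. Treatment of 18 with BCl3 and C6HMe5 (CH2Cl2, −78 °C) gives [(2R,3S)-5-bromo-2-(4-hydroxy-3,5-dimethoxyphenyl)-7-methoxy-2,3-dihydrobenzofuran-3-yl]methanol F5. Commercial 3,5-dihydroxybenzaldehyde is silylated (TBSCl, imidazole, DMF) to 3,5-bis(tert-butyldimethylsilyloxy)benzaldehyde F6 and methylenated (MePPh3Br, KOtBu, THF) to 3,5-bis(tert-butyldimethylsilyloxy)styrene F7. Heck coupling of F5 with F7 under the conditions of step 12 gives the bis-silyl stilbene F8, and TBAF buffered with AcOH in THF releases 22, so the last step is a mild desilylation.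

**Further compounds**

F1 | step 9 | 1-(4-benzyloxy-3,5-dimethoxybenzyl)thiolan-1-ium bromide | COc1cc(C[S+]2CCCC2)cc(OC)c1OCc1ccccc1.[Br-]
F2 | step 9 | racemic trans-2-(4-benzyloxy-3,5-dimethoxyphenyl)-5-bromo-3-[(tert-butyldimethylsilyloxy)methyl]-7-methoxy-2,3-dihydrobenzofuran (both enantiomers) | COc1cc([C@@H]2Oc3c(OC)cc(Br)cc3[C@H]2CO[Si](C)(C)C(C)(C)C)cc(OC)c1OCc1ccccc1.COc1cc([C@H]2Oc3c(OC)cc(Br)cc3[C@@H]2CO[Si](C)(C)C(C)(C)C)cc(OC)c1OCc1ccccc1
F3 | step 9 | racemic trans-[2-(4-benzyloxy-3,5-dimethoxyphenyl)-5-bromo-7-methoxy-2,3-dihydrobenzofuran-3-yl]methanol (both enantiomers) | COc1cc([C@@H]2Oc3c(OC)cc(Br)cc3[C@H]2CO)cc(OC)c1OCc1ccccc1.COc1cc([C@H]2Oc3c(OC)cc(Br)cc3[C@@H]2CO)cc(OC)c1OCc1ccccc1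
F4 | step 1 | 4-bromo-2-iodo-6-methoxyphenol | COc1cc(Br)cc(I)c1O
F5 | step 13 | [(2R,3S)-5-bromo-2-(4-hydroxy-3,5-dimethoxyphenyl)-7-methoxy-2,3-dihydrobenzofuran-3-yl]methanol | COc1cc([C@@H]2Oc3c(OC)cc(Br)cc3[C@H]2CO)cc(OC)c1O
F6 | step 13 | 3,5-bis(tert-butyldimethylsilyloxy)benzaldehyde | O=Cc1cc(O[Si](C)(C)C(C)(C)C)cc(O[Si](C)(C)C(C)(C)C)c1
F7 | step 13 | 3,5-bis(tert-butyldimethylsilyloxy)styrene | C=Cc1cc(O[Si](C)(C)C(C)(C)C)cc(O[Si](C)(C)C(C)(C)C)c1
F8 | step 13 | [(2R,3S)-5-[(E)-2-[3,5-bis(tert-butyldimethylsilyloxy)phenyl]ethenyl]-2-(4-hydroxy-3,5-dimethoxyphenyl)-7-methoxy-2,3-dihydrobenzofuran-3-yl]methanol | COc1cc([C@@H]2Oc3c(OC)cc(/C=C/c4cc(O[Si](C)(C)C(C)(C)C)cc(O[Si](C)(C)C(C)(C)C)c4)cc3[C@H]2CO)cc(OC)c1O
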